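**Retrosynthetic overview**

1. The target ⇐ (desilylation, semihydrogenation of a C3≡C4 alkyne, acetylation, acetal → lactone, C2 inversion, epoxidation) ⇐ ten-membered cycloalkynol 39, whose C13=C14 alkene becomes the epoxide.
2. Key disconnection C1–C2: [2,3]-Wittig ring contraction of the bridged 13-membered propargyl cyclohexenyl ether 37 (O–C13 broken, C1–C2 made). This closes the ten-membered carbocycle after the six-membered ring and the five-membered O-ring (lactone held as its methyl acetal) are in place.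
3. Enabling feature: the homoallylic alcohol HO–C2–C1(quaternary, CH3)–C14=C13 that is latent in the 13,14-epoxide of the six-membered ring, flanked by the C3–C4 unsaturation that acidifies C2–H. The C13 oxygen relays its configuration to C1 and comes back as the epoxide oxygen.
4. 37 ⇐ O–C2 macro-etherification ⇐ C4–C5 Sonogashira ⇐ five-membered ring by C7–O epoxide opening, after C8–C17 anti-carbomagnesiation and directed epoxidation of a C9 propargylic alcohol (from ynone transfer hydrogenation) ⇐ acetylide 22 + bicyclic lactone 14.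
5. 14 ⇐ iodolactonisation and selenoxide transposition of the auxiliary-controlled Diels–Alder adduct of piperylene (C10 set by the auxiliary; C11, C12, C13, then C1, C13/C14 relayed). Ring order: six-membered carbocycle → five-membered O-ring → (temporary 13-membered ether) → ten-membered carbocycle.

Key step: step 24

Remark: positions are given in briarane numbering (C1 quaternary ring-fusion carbon, C2 carbinol, C3=C4 and C5=C6 diene with C16 the CH2OH carbon, C7–C8–C17–C19 lactone, C9 and C12 acetoxy carbons, C10 ring-fusion CH, C11 methyl-bearing carbon, C13/C14 epoxide); salts that arise only by O–H or N–H deprotonation inside a step are not counted as separate intermediates.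

**Route**

Step 1
Reactants: 1 (S)-4-benzyloxazolidin-2-one; 2 (E)-but-2-enoyl chloride
Product: 3 (S)-4-benzyl-3-[(E)-but-2-enoyl]oxazolidin-2-one
Conditions: n-BuLi, THF, −78 °C; then 2, −78 → 0 °C
Reagents that add atoms: none
Why: N-acylation of the lithiated oxazolidinone with an acid chloride is the standard preparation of enoyl imides and touches no stereocentre.

Step 2
Reactants: 3 enoyl imide; 4 (E)-penta-1,3-diene
Product: 5 Diels–Alder adduct, (S)-4-benzyl-3-{[(1R,2S,6S)-2,6-dimethylcyclohex-3-en-1-yl]carbonyl}oxazolidin-2-one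
Conditions: Et2AlCl (1.4 equiv), 4 (5 equiv), CH2Cl2, −30 °C; then 1 M HCl
Reagents that add atoms: none
Why: Lewis-acid-promoted Diels–Alder reaction of the chelated s-cis imide, in which the diene adds to the face opposite the benzyl group (sets C10), endo (C11 methyl cis to the acyl group) and with "ortho" regiochemistry, while the E dienophile puts the C1 methyl trans to the acyl group.

Step 3
Reactants: 5 Diels–Alder adduct
Product: 7 (1R,2S,6S)-2,6-dimethylcyclohex-3-ene-1-carboxylic acid, via peroxy acid 6 (not isolated)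
Conditions: LiOH, H2O2, THF/H2O, 0 °C; Na2SO3; then HCl to pH 2
Reagents that add atoms: hydrogen peroxide, OO
Why: Lithium hydroperoxide cleaves the exocyclic imide carbonyl selectively (acyl substitution), sulfite reduces the peracid, the auxiliary is recovered and no stereocentre is touched.

Step 4
Reactants: 7 cyclohexenecarboxylic acid
Product: 8 iodolactone, 4-iodo-2,8-dimethyl-6-oxabicyclo[3.2.1]octan-7-one
Conditions: I2, KI, NaHCO3, THF/H2O, 0 °C → rt, dark
Reagents that add atoms: iodine, II
Why: Iodolactonisation, in which the carboxylate opens the iodonium ion at C12 from its own face to give the γ-lactone, so that the C12 oxygen is cis to C9 and to the C11 methyl and iodine at C13 is trans to it.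

Step 5
Reactants: 8 iodolactone
Product: 9 unsaturated lactone, 2,8-dimethyl-6-oxabicyclo[3.2.1]oct-3-en-7-one
Conditions: DBU, toluene, 80 °C
Reagents that add atoms: none
Why: E2 dehydroiodination, regioselective because the only hydrogen anti-periplanar to the axial C13–I bond is on C14.

Step 6
Reactants: 9 unsaturated lactone
Product: 10 epoxy lactone (epoxide oxygen on the face away from the lactone bridge)
Conditions: mCPBA, CH2Cl2, 0 °C → rt
Reagents that add atoms: mCPBA, O=C(OO)c1cccc(Cl)c1
Why: Peracid (Prilezhaev) epoxidation from the alkene face that is not covered by the two-atom lactone bridge, which places the epoxide oxygen trans to the C12 oxygen.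

Step 7
Reactants: 10 epoxy lactone
Product: 13 allylic alcohol (1S,4R,5R,8R)-4-hydroxy-2,8-dimethyl-6-oxabicyclo[3.2.1]oct-2-en-7-one, via hydroxy selenide 11 (not isolated), via selenoxide 12 (not isolated)
Conditions: PhSeSePh, NaBH4, EtOH, 0 °C → reflux; then THF, H2O2 (30%), 0 °C → rt
Reagents that add atoms: none
Why: Epoxide → allylic alcohol transposition by selenolate opening and selenoxide syn-elimination: the selenolate attacks trans-diaxially at C14 (remote from the electron-withdrawing lactone oxygen), and the selenoxide eliminates away from the carbinol carbon using the cis hydrogen on C1, so the C13 oxygen keeps its configuration and the alkene moves to C14=C1.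

Step 8
Reactants: 13 allylic alcohol
Product: 14 tetrahydropyranyl ether of 13
Conditions: 3,4-dihydro-2H-pyran, PPTS (cat.), CH2Cl2, rt
Reagents that add atoms: 3,4-dihydro-2H-pyran, C1=COCCC1
Why: Acid-catalysed acetalisation masks the allylic hydroxyl as a base-stable acetal that cannot migrate to a neighbouring alkoxide; the mixture at the new acetal carbon is irrelevant because the group is removed in step 20.

Step 9
Reactants: 15 ethyl (triphenyl-λ5-phosphanylidene)acetate; 16 3-(trimethylsilyl)prop-2-ynal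
Product: 18 ethyl (Z)-2-chloro-5-(trimethylsilyl)pent-2-en-4-ynoate, via chloro ylide 17 (not isolated)
Conditions: 15, N-chlorosuccinimide, CH2Cl2, −20 → 0 °C; then 16, rt
Reagents that add atoms: N-chlorosuccinimide, O=C1CCC(=O)N1Cl
Why: Chlorination of the stabilised ylide followed by a Wittig reaction, which places the ester trans to the alkynyl group and hence chlorine cis to it.

Step 10
Reactants: 18 chloro enynoate
Product: 19 (Z)-2-chloro-5-(trimethylsilyl)pent-2-en-4-yn-1-ol
Conditions: i-Bu2AlH (2.2 equiv), CH2Cl2, −78 °C; aq Rochelle salt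
Reagents that add atoms: none
Why: 1,2-Reduction of the conjugated ester by the aluminium hydride leaves the alkenyl chloride, the silyl alkyne and the double-bond geometry untouched.

Step 11
Reactants: 19 allylic alcohol
Product: 20 tert-butyldiphenylsilyl ether of 19
Conditions: TBDPSCl, imidazole, CH2Cl2, rt
Reagents that add atoms: tert-butyl(chloro)diphenylsilane, CC(C)(C)[Si](Cl)(c1ccccc1)c1ccccc1
Why: Silylation of the primary alcohol gives an ether that survives organometallic bases, mild acid and oxidants until the last step.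

Step 12
Reactants: 20 silyl alkyne
Product: 21 tert-butyl{[(Z)-2-chloropent-2-en-4-yn-1-yl]oxy}diphenylsilane
Conditions: K2CO3 (cat.), MeOH, rt
Reagents that add atoms: none
Why: Methoxide-mediated protodesilylation of the alkynylsilane frees the terminal alkyne and leaves the hindered silyl ether intact.

Step 13
Reactants: 14 lactone; 21 terminal alkyne
Product: 23 hydroxy ynone (C9 ketone; C12 hydroxyl free; C13 OTHP), via lithium acetylide 22 (not isolated)
Conditions: 21, LiN(SiMe3)2, THF, −78 °C; then 14, −78 → −40 °C; aq NH4Cl at −78 °C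
Reagents that add atoms: none
Why: Acetylide addition to the lactone carbonyl gives a tetrahedral alkoxide that is stable at low temperature and collapses on work-up to the ynone, freeing the C12 hydroxyl; the C10 centre is exposed to enolisation only in this compound, which is reduced at once.

Step 14
Reactants: 23 hydroxy ynone
Product: 24 propargylic diol (9R)
Conditions: Ru[(R,R)-TsNCH(Ph)CH(Ph)NH](η6-p-cymene) (2 mol%), i-PrOH, rt
Reagents that add atoms: none
Why: Noyori asymmetric transfer hydrogenation of the ynone, in which the (R,R) catalyst distinguishes the alkynyl from the alkyl side (reagent control), sets C9 under base-free conditions that do not epimerise C10.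

Step 15
Reactants: 24 propargylic diol
Product: 26 dienediol (isopropenyl on C8; E-C8=C7), via alkenylmagnesium chelate 25 (not isolated)
Conditions: CH2=C(CH3)MgBr (5 equiv), CuI (20 mol%), THF, −20 °C → rt; aq NH4Cl
Reagents that add atoms: isopropenylmagnesium bromide, C=C(C)[Mg]Br
Why: Copper-catalysed anti-carbomagnesiation of the propargylic alkoxide, in which the isopropenyl group adds to the alkyne carbon next to the carbinol (C8) and magnesium to C7 within a five-membered chelate, so that after protonation the new C8–C17 bond is cis to C6; the alkenyl chloride is inert to the reagent.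

Step 16
Reactants: 26 dienediol
Product: 27 epoxy diol (C8–C7 epoxide anti to the C9 hydroxyl)
Conditions: VO(acac)2 (5 mol%), t-BuOOH (1.05 equiv), CH2Cl2, −20 → 0 °C
Reagents that add atoms: tert-butyl hydroperoxide, CC(C)(C)OO
Why: Vanadium-catalysed hydroxyl-directed epoxidation, erythro-selective because of A1,2 strain from the substituent geminal to the carbinol, sets C8 and C7 from C9; the allylic alkene reacts much faster than the ring alkene that is only homoallylic to the C12 hydroxyl, and the cis-dialkenyl epoxide is kept cold to avoid Cope rearrangement.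

Step 17
Reactants: 27 epoxy diol
Product: 28 bis(4-methoxybenzyl) ether (C9 and C12)
Conditions: NaH, 4-methoxybenzyl bromide, n-Bu4NI (cat.), THF/DMF, 0 °C → rt
Reagents that add atoms: 4-methoxybenzyl bromide, COc1ccc(CBr)cc1
Why: Williamson etherification of both secondary alkoxides; the neighbouring acetal cannot migrate and the epoxide is stable to the aprotic basic conditions.

Step 18
Reactants: 28 bis-PMB ether
Product: 30 primary alcohol (C19 hydroxyl; C17 set), via alkylborane 29 (not isolated)
Conditions: 9-BBN, THF, 0 °C → rt; then NaBO3·4H2O, H2O, rt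
Reagents that add atoms: sodium perborate, [Na+].[O-]OB=O
Why: Anti-Markovnikov hydroboration–oxidation of the 1,1-disubstituted alkene (the chloroalkene and the ring alkene are much slower with 9-BBN); C17 is set by substrate control, the borane adding anti to the C9 branch of the adjacent quaternary epoxide carbon with the compact epoxide oxygen in the inside position, and perborate avoids strongly basic peroxide.

Step 19
Reactants: 30 primary alcohol
Product: 31 β,γ-epoxy aldehyde
Conditions: Dess–Martin periodinane, pyridine, CH2Cl2, 0 °C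
Reagents that add atoms: none
Why: Dess–Martin oxidation under buffered non-basic conditions gives the aldehyde without enolisation, so C17 is not epimerised and the epoxide is not eliminated; the aldehyde is used directly.

Step 20
Reactants: 31 epoxy aldehyde
Product: 33 cyclic methyl acetal (five-membered O-ring closed; C8 and C13 hydroxyls free), via methyl hemiacetal 32 (not isolated)
Conditions: PPTS (cat.), MeOH/CH2Cl2 (1:4), 0 °C → rt
Reagents that add atoms: methanol, CO
Why: The hemiacetal hydroxyl opens the acid-activated alkenyl epoxide at the allylic carbon C7 with inversion (5-endo opening directed by the alkenyl group), which closes the five-membered ring as its methyl acetal, sets C7 and frees the tertiary C8 hydroxyl; the same mild acid methanolyses the THP ether.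

Step 21
Reactants: 33 cyclic acetal; 34 prop-2-yn-1-ol
Product: 35 enyne triol (C2, C8 and C13 hydroxyls free)
Conditions: PdCl2(MeCN)2 (5 mol%), XPhos (10 mol%), Cs2CO3, MeCN, 65 °C
Reagents that add atoms: none
Why: Copper-free Sonogashira coupling of the alkenyl chloride, made possible by a bulky electron-rich biarylphosphine, installs C2–C4 with retention of the double-bond geometry.

Step 22
Reactants: 35 enyne triol
Product: 36 primary propargylic mesylate
Conditions: MsCl (1.05 equiv), 2,4,6-collidine, CH2Cl2, −20 °C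
Reagents that add atoms: methanesulfonyl chloride, CS(=O)(=O)Cl
Why: Sulfonylation with a hindered base at low temperature is selective for the unhindered primary hydroxyl over the secondary allylic and the tertiary hydroxyl.

Step 23
Reactants: 36 mesylate
Product: 37 bridged 13-membered propargyl cyclohexenyl ether
Conditions: NaH (3 equiv), THF (0.002 M, slow addition), 0 → 45 °C
Reagents that add atoms: none
Why: Intramolecular Williamson etherification under high dilution, in which the C13 alkoxide displaces the propargylic mesylate by SN2; the tertiary C8 alkoxide cannot cyclise because that would place the alkyne in an eight-membered ring, and C13 keeps its configuration.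

Step 24
Reactants: 37 13-membered ether
Product: 39 ten-membered cycloalkynol (C1 quaternary; C13=C14; C2 carbinol epimeric to the natural one), via dilithio ether 38 (not isolated)
Conditions: n-BuLi (3 equiv), THF/pentane, −78 → −30 °C; aq NH4Cl
Reagents that add atoms: none
Why: n-BuLi first forms the C8 lithium alkoxide and then removes a proton from the propargylic O–CH2 group (C2, the most acidic C–H because the anion is delocalised into the enyne), and carbanion 38 rearranges by a concerted suprafacial [2,3]-sigmatropic (Wittig) shift through a five-membered envelope C2–O–C13–C14=C1 that breaks O–C13, makes C1–C2 and moves the alkene to C13=C14. The closest known reaction type is the [2,3]-Wittig ring contraction of 13-membered propargyl allyl ethers to ten-membered cycloalkynols used for germacrane-type carbocycles. The ten-membered carbocycle is closed by ring contraction (13 → 10: the ether oxygen, C13 and C14 leave the ring while the new bond forms inside a five-membered cyclic transition state), so no end-to-end closure of a medium ring is required. C1 is set by 1,3-transfer of chirality, because the new bond must form on the cyclohexene face that carries the C13–O bond, which puts C2 trans to C9 and the C1 methyl trans to H-10; C2 is set by the tether, because the alkynyl arm has to point towards C10 while the O–C2 bond lies over the six-membered ring, and this gives the C2 epimer of the natural carbinol, which is used to deliver the epoxide in step 25 and is inverted in steps 26 and 27. The step needs deprotonation at C2 instead of at C13–H or the benzylic CH2 groups, which the propargylic conjugation secures, and [2,3] over [1,2] shift, which the low temperature secures; no base-sensitive group is present because the lactone is held as its methyl acetal and the acetates are introduced later.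

Step 25
Reactants: 39 cycloalkynol
Product: 40 13,14-epoxide
Conditions: VO(acac)2 (5 mol%), t-BuOOH, CH2Cl2, 0 °C → rt
Reagents that add atoms: tert-butyl hydroperoxide, CC(C)(C)OO
Why: Vanadium-catalysed epoxidation directed by the homoallylic C2 hydroxyl, which sits over C13=C14 on the face the ether oxygen has just left, delivers the epoxide oxygen to that face, anti to the C12 ether and the C1 methyl; the alkyne is inert and the conjugated C5=C6 bond next to the hindered tertiary hydroxyl is slower.

Step 26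
Reactants: 40 epoxy alcohol
Product: 41 ynone (C2 ketone)
Conditions: Dess–Martin periodinane, pyridine, CH2Cl2, 0 °C → rt
Reagents that add atoms: none
Why: Dess–Martin oxidation of the secondary propargylic alcohol (the tertiary alcohol is inert) erases the unnatural C2 configuration.

Step 27
Reactants: 41 ynone
Product: 42 propargylic alcohol with the natural C2 configuration
Conditions: (R)-2-methyl-CBS-oxazaborolidine (1.2 equiv), BH3·SMe2, THF, −30 °C; MeOH
Reagents that add atoms: none
Why: Corey–Bakshi–Shibata reduction, in which the alkynyl group acts as the small and the quaternary C1 as the large substituent, so the (R)-oxazaborolidine delivers hydride to the face that gives the natural C2 carbinol (reagent control); epoxide, acetal and ethers are inert to borane at this temperature.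

Step 28
Reactants: 42 propargylic alcohol
Product: 43 C2 tert-butyldimethylsilyl ether
Conditions: TBSOTf, 2,6-lutidine, CH2Cl2, −78 °C
Reagents that add atoms: tert-butyldimethylsilyl trifluoromethanesulfonate, CC(C)(C)[Si](C)(C)OS(=O)(=O)C(F)(F)F
Why: Silylation of the secondary hydroxyl at −78 °C, where the hindered tertiary C8 hydroxyl is much slower, protects C2 through the acetylation.

Step 29
Reactants: 43 methyl acetal
Product: 44 lactol
Conditions: AcOH/THF/H2O (3:1:1), 35 °C
Reagents that add atoms: water, O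
Why: Mild aqueous acid hydrolyses the 2-methoxytetrahydrofuran acetal, conditions under which the non-allylic disubstituted epoxide and the PMB, TBS and TBDPS ethers survive.

Step 30
Reactants: 44 lactol
Product: 45 γ-lactone
Conditions: TEMPO (10 mol%), PhI(OAc)2, CH2Cl2, rt
Reagents that add atoms: none
Why: Oxoammonium-mediated oxidation converts the lactol into the lactone; the only other free hydroxyl is tertiary.

Step 31
Reactants: 45 lactone
Product: 46 C9,C12-diol
Conditions: DDQ, CH2Cl2/pH 7 buffer (10:1), 0 °C → rt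
Reagents that add atoms: none
Why: Oxidative cleavage of both 4-methoxybenzyl ethers with DDQ in wet solvent at neutral pH frees the C9 and C12 hydroxyls without touching silyl ethers, epoxide, lactone or enyne.

Step 32
Reactants: 46 diol
Product: 47 C9,C12-diacetate
Conditions: Ac2O, pyridine, DMAP (cat.), CH2Cl2, 0 °C → rt
Reagents that add atoms: acetic anhydride, CC(=O)OC(C)=O
Why: DMAP-catalysed acetylation esterifies the two secondary hydroxyls, whereas the tertiary C8 hydroxyl is not acylated under these mild conditions.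

Step 33
Reactants: 47 enyne diacetate
Product: 48 (3Z,5E)-diene
Conditions: H2 (1 atm), Pd/CaCO3 poisoned with Pb(OAc)2 (Lindlar catalyst), quinoline, EtOAc, rt
Reagents that add atoms: none
Why: Lindlar semihydrogenation adds hydrogen syn to the alkyne and gives the Z C3=C4 bond of the ring diene; quinoline suppresses over-reduction and the epoxide is inert.

Step 34
Reactants: 48 bis-silyl ether
Product: 49 target
Conditions: HF·pyridine, pyridine, THF, 0 °C → rt
Reagents that add atoms: none
Why: Buffered fluoride cleavage of the TBS and TBDPS ethers liberates the C2 and C16 hydroxyls and leaves acetates, lactone, epoxide and diene untouched.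

**Compound list**

1 | (S)-4-benzyloxazolidin-2-one | O=C1N[C@@H](Cc2ccccc2)CO1 | starting material
2 | (E)-but-2-enoyl chloride | C/C=C/C(Cl)=O | starting material
3 | (S)-4-benzyl-3-[(E)-but-2-enoyl]oxazolidin-2-one | C/C=C/C(=O)N1[C@@H](Cc2ccccc2)COC1=O | intermediate
4 | (E)-penta-1,3-diene | C/C=C/C=C | starting material
5 | (S)-4-benzyl-3-{[(1R,2S,6S)-2,6-dimethylcyclohex-3-en-1-yl]carbonyl}oxazolidin-2-one | O=C([C@H]1[C@@H](C)C=CC[C@@H]1C)N1[C@@H](Cc2ccccc2)COC1=O | intermediate
6 | (1R,2S,6S)-2,6-dimethylcyclohex-3-ene-1-carboperoxoic acid | O=C(OO)[C@H]1[C@@H](C)C=CC[C@@H]1C | intermediate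
7 | (1R,2S,6S)-2,6-dimethylcyclohex-3-ene-1-carboxylic acid | O=C(O)[C@H]1[C@@H](C)C=CC[C@@H]1C | intermediate
8 | 4-iodo-2,8-dimethyl-6-oxabicyclo[3.2.1]octan-7-one, iodine trans to the lactone oxygen | C[C@@H]1[C@H]2[C@@H](C)C[C@@H](I)[C@@H]1OC2=O | intermediate
9 | 2,8-dimethyl-6-oxabicyclo[3.2.1]oct-3-en-7-one | C[C@@H]1[C@H]2[C@@H](C)C=C[C@@H]1OC2=O | intermediate
10 | 3,4-epoxide of 9, oxygen on the face away from the lactone bridge | C[C@@H]1[C@H]2[C@@H](C)[C@H]3O[C@H]3[C@@H]1OC2=O | intermediate
11 | 4-hydroxy-2,8-dimethyl-3-(phenylselanyl)-6-oxabicyclo[3.2.1]octan-7-one, OH and SePh trans | C[C@@H]1[C@H]2[C@@H](C)[C@H]([Se]c3ccccc3)[C@@H](O)[C@@H]1OC2=O | intermediate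
12 | selenoxide of 11 | C[C@@H]1[C@H]2[C@@H](C)[C@H]([Se](=O)c3ccccc3)[C@@H](O)[C@@H]1OC2=O | intermediate
13 | (1S,4R,5R,8R)-4-hydroxy-2,8-dimethyl-6-oxabicyclo[3.2.1]oct-2-en-7-one | C[C@@H]1[C@H]2C(C)=C[C@@H](O)[C@@H]1OC2=O | intermediate
14 | tetrahydropyran-2-yl ether of 13 (mixture at the acetal carbon) | C[C@@H]1[C@H]2C(C)=C[C@@H](OC3CCCCO3)[C@@H]1OC2=O | intermediate
15 | ethyl (triphenyl-λ5-phosphanylidene)acetate | CCOC(=O)C=P(c1ccccc1)(c1ccccc1)c1ccccc1 | starting material
16 | 3-(trimethylsilyl)prop-2-ynal | C[Si](C)(C)C#CC=O | starting material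
17 | ethyl chloro(triphenyl-λ5-phosphanylidene)acetate | CCOC(=O)C(Cl)=P(c1ccccc1)(c1ccccc1)c1ccccc1 | intermediate
18 | ethyl (Z)-2-chloro-5-(trimethylsilyl)pent-2-en-4-ynoate | CCOC(=O)/C(Cl)=C/C#C[Si](C)(C)C | intermediate
19 | (Z)-2-chloro-5-(trimethylsilyl)pent-2-en-4-yn-1-ol | OC/C(Cl)=C/C#C[Si](C)(C)C | intermediate
20 | tert-butyl{[(Z)-2-chloro-5-(trimethylsilyl)pent-2-en-4-yn-1-yl]oxy}diphenylsilane | CC(C)(C)[Si](OC/C(Cl)=C/C#C[Si](C)(C)C)(c1ccccc1)c1ccccc1 | intermediate
21 | tert-butyl{[(Z)-2-chloropent-2-en-4-yn-1-yl]oxy}diphenylsilane | CC(C)(C)[Si](OC/C(Cl)=C/C#C)(c1ccccc1)c1ccccc1 | intermediate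
22 | lithium acetylide of 21 | CC(C)(C)[Si](OC/C(Cl)=C/C#C[Li])(c1ccccc1)c1ccccc1 | intermediate
23 | hydroxy ynone: cyclohexene with C9 ketone bearing the (Z)-chloroenyne chain, C12 hydroxyl free, C13 OTHP | O[C@@H]1[C@H](C)[C@H](C(=O)C#C/C=C(Cl)/CO[Si](c2ccccc2)(c2ccccc2)C(C)(C)C)C(C)=C[C@H]1OC1CCCCO1 | intermediate
24 | (9R)-propargylic diol from 23 | O[C@@H]1[C@H](C)[C@H]([C@@H](O)C#C/C=C(Cl)/CO[Si](c2ccccc2)(c2ccccc2)C(C)(C)C)C(C)=C[C@H]1OC1CCCCO1 | intermediate
25 | five-membered alkenylmagnesium alkoxide chelate (Mg on C7, isopropenyl on C8), C12 OMgBr | Br[Mg]O[C@@H]1[C@H](C)[C@H]([C@H]2O[Mg]C(/C=C(Cl)/CO[Si](c3ccccc3)(c3ccccc3)C(C)(C)C)=C2C(C)=C)C(C)=C[C@H]1OC1CCCCO1 | intermediate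
26 | dienediol: isopropenyl on C8, (E)-C8=C7 with the isopropenyl group cis to C6 | O[C@@H]1[C@H](C)[C@H]([C@@H](O)/C(C(C)=C)=C/C=C(Cl)/CO[Si](c2ccccc2)(c2ccccc2)C(C)(C)C)C(C)=C[C@H]1OC1CCCCO1 | intermediate
27 | epoxy diol: C8–C7 epoxide anti to the C9 hydroxyl | O[C@@H]1[C@H](C)[C@H]([C@@H](O)[C@@]2(C(C)=C)O[C@@H]2/C=C(Cl)/CO[Si](c2ccccc2)(c2ccccc2)C(C)(C)C)C(C)=C[C@H]1OC1CCCCO1 | intermediate
28 | C9,C12-bis(4-methoxybenzyl) ether of 27 | COc1ccc(CO[C@@H]2[C@H](C)[C@H]([C@@H](OCc3ccc(OC)cc3)[C@@]3(C(C)=C)O[C@@H]3/C=C(Cl)/CO[Si](c3ccccc3)(c3ccccc3)C(C)(C)C)C(C)=C[C@H]2OC2CCCCO2)cc1 | intermediate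
29 | B-alkyl-9-borabicyclo[3.3.1]nonane from 28 (boron on C19) | COc1ccc(CO[C@@H]2[C@H](C)[C@H]([C@@H](OCc3ccc(OC)cc3)[C@@]3([C@@H](C)CB4C5CCCC4CCC5)O[C@@H]3/C=C(Cl)/CO[Si](c3ccccc3)(c3ccccc3)C(C)(C)C)C(C)=C[C@H]2OC2CCCCO2)cc1 | intermediate
30 | primary alcohol (C19 OH, C17 methyl-bearing stereocentre set) | COc1ccc(CO[C@@H]2[C@H](C)[C@H]([C@@H](OCc3ccc(OC)cc3)[C@@]3([C@@H](C)CO)O[C@@H]3/C=C(Cl)/CO[Si](c3ccccc3)(c3ccccc3)C(C)(C)C)C(C)=C[C@H]2OC2CCCCO2)cc1 | intermediate
31 | β,γ-epoxy aldehyde (C19 aldehyde) | COc1ccc(CO[C@@H]2[C@H](C)[C@H]([C@@H](OCc3ccc(OC)cc3)[C@@]3([C@@H](C)C=O)O[C@@H]3/C=C(Cl)/CO[Si](c3ccccc3)(c3ccccc3)C(C)(C)C)C(C)=C[C@H]2OC2CCCCO2)cc1 | intermediate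
32 | methyl hemiacetal of 31 | COc1ccc(CO[C@@H]2[C@H](C)[C@H]([C@@H](OCc3ccc(OC)cc3)[C@@]3([C@@H](C)C(O)OC)O[C@@H]3/C=C(Cl)/CO[Si](c3ccccc3)(c3ccccc3)C(C)(C)C)C(C)=C[C@H]2OC2CCCCO2)cc1 | intermediate
33 | cyclic methyl acetal: 2-methoxytetrahydrofuran ring (C19, C17, C8, C7, O), C8 OH cis to the C17 methyl and to C6, C13 OH free, mixture at C19 | COc1ccc(CO[C@@H]2[C@H](C)[C@H]([C@@H](OCc3ccc(OC)cc3)[C@]3(O)[C@@H](C)C(OC)O[C@H]3/C=C(Cl)/CO[Si](c3ccccc3)(c3ccccc3)C(C)(C)C)C(C)=C[C@H]2O)cc1 | intermediate
34 | prop-2-yn-1-ol | C#CCO | starting material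
35 | enyne triol: C5 carries the 3-hydroxyprop-1-ynyl group cis to C7 | COc1ccc(CO[C@@H]2[C@H](C)[C@H]([C@@H](OCc3ccc(OC)cc3)[C@]3(O)[C@@H](C)C(OC)O[C@H]3/C=C(C#CCO)/CO[Si](c3ccccc3)(c3ccccc3)C(C)(C)C)C(C)=C[C@H]2O)cc1 | intermediate
36 | primary propargylic mesylate of 35 | COc1ccc(CO[C@@H]2[C@H](C)[C@H]([C@@H](OCc3ccc(OC)cc3)[C@]3(O)[C@@H](C)C(OC)O[C@H]3/C=C(C#CCOS(C)(=O)=O)/CO[Si](c3ccccc3)(c3ccccc3)C(C)(C)C)C(C)=C[C@H]2O)cc1 | intermediate
37 | bridged 13-membered ether: C13–O–C2H2–C3≡C4–C5=C6–C7–C8–C9–C10, spanning the cyclohexene C13–C14=C1–C10 | COc1ccc(CO[C@@H]2[C@H](C)[C@@H]3[C@@H](OCc4ccc(OC)cc4)[C@]4(O)[C@@H](C)C(OC)O[C@H]4/C=C(CO[Si](c4ccccc4)(c4ccccc4)C(C)(C)C)\C#CCO[C@@H]2C=C3C)cc1 | intermediate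
38 | dilithio species of 37 (C8 OLi, C2 Li) | COc1ccc(CO[C@@H]2[C@H](C)[C@@H]3[C@@H](OCc4ccc(OC)cc4)[C@]4(O[Li])[C@@H](C)C(OC)O[C@H]4/C=C(CO[Si](c4ccccc4)(c4ccccc4)C(C)(C)C)\C#CC([Li])O[C@@H]2C=C3C)cc1 | intermediate
39 | ten-membered cycloalkynol: C1 quaternary (methyl trans to H-10), C13=C14, C2 hydroxyl epimeric to the natural one | COc1ccc(CO[C@@H]2[C@H](C)[C@@H]3[C@@H](OCc4ccc(OC)cc4)[C@]4(O)[C@@H](C)C(OC)O[C@H]4/C=C(CO[Si](c4ccccc4)(c4ccccc4)C(C)(C)C)\C#C[C@@H](O)[C@@]3(C)C=C2)cc1 | intermediate
40 | 13,14-epoxide of 39, oxygen syn to C2 and anti to the C12 ether | COc1ccc(CO[C@@H]2[C@H](C)[C@@H]3[C@@H](OCc4ccc(OC)cc4)[C@]4(O)[C@@H](C)C(OC)O[C@H]4/C=C(CO[Si](c4ccccc4)(c4ccccc4)C(C)(C)C)\C#C[C@@H](O)[C@@]3(C)[C@H]4O[C@@H]24)cc1 | intermediate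
41 | C2 ynone | COc1ccc(CO[C@@H]2[C@H](C)[C@@H]3[C@@H](OCc4ccc(OC)cc4)[C@]4(O)[C@@H](C)C(OC)O[C@H]4/C=C(CO[Si](c4ccccc4)(c4ccccc4)C(C)(C)C)\C#CC(=O)[C@@]3(C)[C@H]4O[C@@H]24)cc1 | intermediate
42 | propargylic alcohol with the natural C2 configuration | COc1ccc(CO[C@@H]2[C@H](C)[C@@H]3[C@@H](OCc4ccc(OC)cc4)[C@]4(O)[C@@H](C)C(OC)O[C@H]4/C=C(CO[Si](c4ccccc4)(c4ccccc4)C(C)(C)C)\C#C[C@H](O)[C@@]3(C)[C@H]4O[C@@H]24)cc1 | intermediate
43 | C2 TBS ether of 42 | COc1ccc(CO[C@@H]2[C@H](C)[C@@H]3[C@@H](OCc4ccc(OC)cc4)[C@]4(O)[C@@H](C)C(OC)O[C@H]4/C=C(CO[Si](c4ccccc4)(c4ccccc4)C(C)(C)C)\C#C[C@H](O[Si](C)(C)C(C)(C)C)[C@@]3(C)[C@H]4O[C@@H]24)cc1 | intermediate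
44 | lactol (C19 OH, mixture at C19) | COc1ccc(CO[C@@H]2[C@H](C)[C@@H]3[C@@H](OCc4ccc(OC)cc4)[C@]4(O)[C@@H](C)C(O)O[C@H]4/C=C(CO[Si](c4ccccc4)(c4ccccc4)C(C)(C)C)\C#C[C@H](O[Si](C)(C)C(C)(C)C)[C@@]3(C)[C@H]4O[C@@H]24)cc1 | intermediate
45 | γ-lactone | COc1ccc(CO[C@@H]2[C@H](C)[C@@H]3[C@@H](OCc4ccc(OC)cc4)[C@]4(O)[C@@H](C)C(=O)O[C@H]4/C=C(CO[Si](c4ccccc4)(c4ccccc4)C(C)(C)C)\C#C[C@H](O[Si](C)(C)C(C)(C)C)[C@@]3(C)[C@H]4O[C@@H]24)cc1 | intermediate
46 | C9,C12-diol (C8 OH also free) | O[C@@H]1[C@H](C)[C@@H]2[C@@H](O)[C@]3(O)[C@@H](C)C(=O)O[C@H]3/C=C(CO[Si](c3ccccc3)(c3ccccc3)C(C)(C)C)\C#C[C@H](O[Si](C)(C)C(C)(C)C)[C@@]2(C)[C@H]3O[C@@H]13 | intermediate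
47 | C9,C12-diacetate | CC(=O)O[C@@H]1[C@H](C)[C@@H]2[C@@H](OC(C)=O)[C@]3(O)[C@@H](C)C(=O)O[C@H]3/C=C(CO[Si](c3ccccc3)(c3ccccc3)C(C)(C)C)\C#C[C@H](O[Si](C)(C)C(C)(C)C)[C@@]2(C)[C@H]3O[C@@H]13 | intermediate
48 | (3Z,5E)-diene, C2 OTBS, C16 OTBDPS | CC(=O)O[C@@H]1[C@H](C)[C@@H]2[C@@H](OC(C)=O)[C@]3(O)[C@@H](C)C(=O)O[C@H]3/C=C(CO[Si](c3ccccc3)(c3ccccc3)C(C)(C)C)\C=C/[C@H](O[Si](C)(C)C(C)(C)C)[C@@]2(C)[C@H]3O[C@@H]13 | intermediate
49 | target | CC(=O)O[C@@H]1[C@H](C)[C@@H]2[C@@H](OC(C)=O)[C@@]3(O)[C@H](/C=C(CO)\C=C/[C@H](O)[C@@]2(C)[C@H]2O[C@@H]12)OC(=O)[C@@H]3C | target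

**Totals**

Total step count: 34. Longest linear sequence: 30 steps (steps 1–8 and 13–34, from (S)-4-benzyloxazolidin-2-one); the chloroenyne branch (steps 9–12) is 4 steps.

**Steps most likely to fail**

1. Step 24. The carbanion may not reach the bridged envelope transition state, so that a [1,2]-shift, proton return or decomposition of the propargylic anion wins over ring contraction. Fallback, setting out from 33 and coming back at 41: the quaternary centre and the ring are made in two separate events. Sonogashira coupling of 33 with ethynyltrimethylsilane gives the silyl enyne F1. O-Alkylation of its C13 hydroxyl with Bu3SnCH2I (KH) gives the stannylmethyl ether F2. Tin–lithium exchange (n-BuLi, −78 °C) triggers the open-chain [2,3]-Wittig–Still rearrangement to the C1-quaternary primary alcohol F3, with the same 1,3-transfer of chirality. N-Iodosuccinimide with catalytic AgNO3 converts the alkynylsilane into the iodoalkyne F4, and Dess–Martin oxidation gives the aldehyde F5. An intramolecular Nozaki–Hiyama–Kishi reaction (CrCl2, catalytic NiCl2, THF/DMF, high dilution) then closes the ten-membered ring at C2–C3 and gives 39 together with its C2 epimer F6. Both are taken through steps 25 and 26 and meet at ynone 41.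

2. Step 23. Intermolecular alkylation (oligomerisation) or slow closure of the bridged ring may outrun formation of the 13-membered ether. Fallback, setting out from 33 and coming back at 37: the ether bond is made first, intermolecularly, and the ring is closed by carbon–carbon coupling instead. The C13 alkoxide of 33 is alkylated with propargyl bromide (NaH, THF) to give the propargyl ether F7. An intramolecular copper-free Sonogashira coupling of its terminal alkyne with the alkenyl chloride (PdCl2(MeCN)2, XPhos, Cs2CO3, MeCN, high dilution) then forms the C4–C5 bond and gives 37.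

3. Step 15. Carbometalation of the hindered internal enyne may be slow or lose its regiocontrol, and the copper reagent may attack the alkenyl chloride. Fallback, setting out from 24 and coming back at 26: hydrometalation followed by cross-coupling. Ruthenium-catalysed trans-hydrostannation ([(C5Me5)RuCl]4, Bu3SnH, CH2Cl2), directed by the free propargylic hydroxyl, places tin on C8 and hydrogen trans to it on C7 to give the alkenylstannane F8. A Stille coupling with 2-bromopropene (Pd(PPh3)4, copper thiophene-2-carboxylate CuO2CC4H3S, DMF) then gives 26 with the same alkene geometry.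

Further compounds
F1 | step 24 | silyl enyne: 33 with the chlorine replaced by a (trimethylsilyl)ethynyl group | COc1ccc(CO[C@@H]2[C@H](C)[C@H]([C@@H](OCc3ccc(OC)cc3)[C@]3(O)[C@@H](C)C(OC)O[C@H]3/C=C(C#C[Si](C)(C)C)/CO[Si](c3ccccc3)(c3ccccc3)C(C)(C)C)C(C)=C[C@H]2O)cc1
F2 | step 24 | C13 (tributylstannyl)methyl ether of F1 | COc1ccc(CO[C@@H]2[C@H](C)[C@H]([C@@H](OCc3ccc(OC)cc3)[C@]3(O)[C@@H](C)C(OC)O[C@H]3/C=C(C#C[Si](C)(C)C)/CO[Si](c3ccccc3)(c3ccccc3)C(C)(C)C)C(C)=C[C@H]2OC[Sn](CCCC)(CCCC)CCCC)cc1
F3 | step 24 | rearranged primary alcohol: C1 quaternary with CH2OH (C2), C13=C14 | COc1ccc(CO[C@@H]2[C@H](C)[C@H]([C@@H](OCc3ccc(OC)cc3)[C@]3(O)[C@@H](C)C(OC)O[C@H]3/C=C(C#C[Si](C)(C)C)/CO[Si](c3ccccc3)(c3ccccc3)C(C)(C)C)[C@@](C)(CO)C=C2)cc1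
F4 | step 24 | iodoalkyne of F3 | COc1ccc(CO[C@@H]2[C@H](C)[C@H]([C@@H](OCc3ccc(OC)cc3)[C@]3(O)[C@@H](C)C(OC)O[C@H]3/C=C(C#CI)/CO[Si](c3ccccc3)(c3ccccc3)C(C)(C)C)[C@@](C)(CO)C=C2)cc1
F5 | step 24 | C2 aldehyde of F4 | COc1ccc(CO[C@@H]2[C@H](C)[C@H]([C@@H](OCc3ccc(OC)cc3)[C@]3(O)[C@@H](C)C(OC)O[C@H]3/C=C(C#CI)/CO[Si](c3ccccc3)(c3ccccc3)C(C)(C)C)[C@@](C)(C=O)C=C2)cc1
F6 | step 24 | C2 epimer of 39 (natural C2 configuration) | COc1ccc(CO[C@@H]2[C@H](C)[C@@H]3[C@@H](OCc4ccc(OC)cc4)[C@]4(O)[C@@H](C)C(OC)O[C@H]4/C=C(CO[Si](c4ccccc4)(c4ccccc4)C(C)(C)C)\C#C[C@H](O)[C@@]3(C)C=C2)cc1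
F7 | step 23 | C13 prop-2-ynyl ether of 33 | COc1ccc(CO[C@@H]2[C@H](C)[C@H]([C@@H](OCc3ccc(OC)cc3)[C@]3(O)[C@@H](C)C(OC)O[C@H]3/C=C(Cl)/CO[Si](c3ccccc3)(c3ccccc3)C(C)(C)C)C(C)=C[C@H]2OCC#C)cc1
F8 | step 15 | alkenylstannane: tributylstannyl on C8, cis to C6 | O[C@@H]1[C@H](C)[C@H]([C@@H](O)/C([Sn](CCCC)(CCCC)CCCC)=C/C=C(Cl)/CO[Si](c2ccccc2)(c2ccccc2)C(C)(C)C)C(C)=C[C@H]1OC1CCCCO1
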